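**Strategy.** The ten-membered ring (C1–C10, clerodane numbering) is closed at the bond joining its two adjacent stereocentres, the methyl-bearing CH (C8) and the quaternary carbon with CH3 and the 2-(furan-3-yl)ethyl chain (C9), by an anionic oxy-Cope ring expansion. The precursor is a six-membered ring: a trans-1,6-dialkenylcyclohex-2-en-1-ol cis-fused to a menthyloxy butyrolactone, built by an auxiliary-controlled Diels–Alder reaction and an alkenylcerium addition. One chair [3,3] shift trades the cyclohexene C1–C6 bond for C8–C9, sets both stereocentres from two E alkenes and leaves a C1 ketone that becomes the dienoate; the lactone acetal later unfolds into the methyl ester and the enol acetate.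

Key step: step 10

Remark on numbering: the ring carbons are C1–C10; C4 carries the ester carbon C18, C5 carries C19, C8 carries CH3 (C17), C9 carries CH3 (C20) and the chain C11–C12–furan. The same numbers are used for these atoms in every precursor.

Remark on one assumption: the acetal carbon of 9 is assumed to crystallise as the (5S) epimer with (+)-menthol, the mirror image of the (−)-menthol series.

**Step 1**
Reactants: 1 (E)-pent-3-enoic acid
Product: 3 (E)-N-methoxy-N-methylpent-3-enamide, via acyl imidazolide 2 (not isolated)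
Conditions: CDI, CH2Cl2, 0 °C → rt; then MeNH(OMe)·HCl, rt
Reagents that add atoms: N,O-dimethylhydroxylamine hydrochloride, CNOC.Cl
Why: Carbonyldiimidazole activation followed by amide formation (Weinreb amide synthesis) is near-neutral, so the β,γ-alkene should keep its position and E geometry; no stereocentre is formed.

**Step 2**
Reactants: 3 (E)-N-methoxy-N-methylpent-3-enamide
Product: 5 (E)-hepta-1,5-dien-3-one, via magnesium hemiaminal 4 (not isolated)
Conditions: CH2=CHMgBr, THF, −78 → 0 °C; poured into cold 1 M HCl
Reagents that add atoms: vinylmagnesium bromide, C=C[Mg]Br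
Why: Weinreb ketone synthesis: the chelated tetrahedral intermediate stops at mono-addition and releases the vinyl ketone only on the cold acidic quench, which keeps the liberated amine protonated so that it cannot add to the enone; no stereocentre is formed.

**Step 3**
Reactants: 5 (E)-hepta-1,5-dien-3-one
Product: 6 (3Z,5E)-3-(tert-butyldimethylsilyloxy)hepta-1,3,5-triene
Conditions: TBSOTf, Et3N, Et2O, −78 → 0 °C
Reagents that add atoms: tert-butyldimethylsilyl trifluoromethanesulfonate, CC(C)(C)[Si](C)(C)OS(=O)(=O)C(F)(F)F
Why: Soft enolisation (silyl triflate and amine) removes a proton from the CH2 that is both α to the ketone and allylic; the 3Z silyl dienol ether (OSi cis to propenyl) is expected because the other isomer would place vinyl and propenyl cis on the planar triene, and the 5E alkene is not touched.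

**Step 4**
Reactants: 7 5-hydroxyfuran-2(5H)-one + 8 (+)-menthol
Product: 9 (5S)-5-[(+)-menthyloxy]furan-2(5H)-one
Conditions: camphorsulfonic acid (cat.), toluene, reflux (Dean–Stark); crystallisation from petroleum ether
Reagents that add atoms: none
Why: Acid-catalysed acetalisation (pseudo-ester formation) of the cyclic hemiacetal; the acetal centre epimerises under acid and the (5S) diastereomer should be removed by crystallisation (crystallisation-induced diastereomer enrichment), which sets the only new stereocentre.

**Step 5**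
Reactants: 10 3-(bromomethyl)furan + 11 trimethyl(prop-1-yn-1-yl)silane
Product: 14 3-(but-3-yn-1-yl)furan, via lithiated silylpropyne 12 (not isolated), via silylalkyne 13 (not isolated)
Conditions: 11, n-BuLi, THF, −78 °C; 10, −78 → 0 °C; then K2CO3 (cat.), MeOH, rt
Reagents that add atoms: none
Why: Propargylic lithiation of the silylpropyne and SN2 alkylation by the reactive furylmethyl bromide (the silyl group blocks the alkyne terminus), then methanolytic C–Si cleavage; no stereocentre is formed.

**Step 6**
Reactants: 14 3-(but-3-yn-1-yl)furan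
Product: 16 3-[(E)-4-iodo-3-methylbut-3-en-1-yl]furan, via alkenylalane 15 (not isolated)
Conditions: AlMe3, Cp2ZrCl2 (cat.), CH2Cl2, 0 °C → rt; then I2, THF, −30 → 0 °C
Reagents that add atoms: trimethylaluminium, C[Al](C)C; iodine, II
Why: Negishi zirconium-catalysed carboalumination adds CH3 and Al syn across the terminal alkyne with CH3 on the internal carbon, and iododealumination goes with retention, so the E iodoalkene (I cis to CH3) should result.

**Step 7**
Reactants: 6 (3Z,5E)-3-(tert-butyldimethylsilyloxy)hepta-1,3,5-triene + 9 (5S)-5-[(+)-menthyloxy]furan-2(5H)-one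
Product: 17 Diels–Alder adduct (bicyclic silyl enol ether lactone)
Conditions: toluene, BHT (cat.), 110 °C, sealed tube
Reagents that add atoms: none
Why: Thermal Diels–Alder reaction: the 2-silyloxy group makes C6 the nucleophilic diene terminus, which bonds to the butenolide β-carbon (C5) and so puts C18 on C4 and C19 on C5; addition anti to the menthyloxy group through the endo transition state should set C4, C5 and C6 (H4, H5, H6 all cis, propenyl cis to the lactone) in absolute terms from the (S) acetal carbon.

**Step 8**
Reactants: 17 Diels–Alder adduct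
Product: 18 bicyclic enone lactone
Conditions: Pd(OAc)2 (1.1 equiv), MeCN, rt
Reagents that add atoms: none
Why: Saegusa oxidation: the silyl enol ether gives a divalent palladium enolate at C2, and β-hydride elimination from C3 forms the C2=C3 enone; no stereocentre is created and the neutral medium should leave the epimerisable C6 alone.

**Step 9**
Reactants: 16 3-[(E)-4-iodo-3-methylbut-3-en-1-yl]furan + 18 bicyclic enone lactone
Product: 21 trans-1,6-dialkenylcyclohex-2-en-1-ol, via alkenyllithium 19 (not isolated), via alkenylcerium dichloride 20 (not isolated)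
Conditions: 16, t-BuLi (2 equiv), Et2O, −78 °C; CeCl3, THF, −78 °C; then 18, −78 °C; aq. NH4Cl
Reagents that add atoms: none
Why: Iodine–lithium exchange and transmetalation give a weakly basic alkenylcerium reagent that should add 1,2 to the ketone (organocerium carbonyl addition) instead of deprotonating C4 or C6 or attacking the lactone; attack on the convex face of the cis-fused bicycle (the face of H4, H5, H6) sets the C1 carbinol with the new alkenyl group trans to the propenyl group.

**Step 10**
Reactants: 21 trans-1,6-dialkenylcyclohex-2-en-1-ol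
Product: 24 ten-membered (2Z,6E)-dienone, via potassium alkoxide 22 (not isolated), via potassium dienolate 23 (not isolated)
Conditions: KN(SiMe3)2, 18-crown-6, THF, −40 → 0 °C; then AcOH, −78 °C
Reagents that add atoms: none
Why: Deprotonation gives alkoxide 22, whose 1,5-diene C9=C10–C1(O−)–C6–C7=C8 undergoes the charge-accelerated [3,3] sigmatropic shift (anionic oxy-Cope rearrangement), breaking C1–C6 and forming C8–C9 to give dienolate 23, which is protonated at C10. The closest known reaction type is the oxy-Cope ring expansion of trans-1,2-dialkenylcyclohexanols to (E)-cyclodec-5-enones. The ten-membered ring is closed by ring expansion of the cyclohexene by four atoms, not by end-to-end cyclisation, so no high dilution is needed. The trans-diequatorial alkenyl groups allow only the chair transition state, in which the E-propenyl CH3 is equatorial on C8 and the E-alkenyl group places CH3 axial and the furylethyl chain equatorial on C9; with the face fixed by C1 and C6 this should give 8R and 9R and the E C6=C7 alkene. The step needs periselectivity over the [3,3] path through the ring alkene C2=C3 (possible only through a boat) and chemoselectivity over attack of the alkoxide or the dienolate on the lactone carbonyl, which the chair geometry, the low temperature and the cold acidic quench should secure.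

**Step 11**
Reactants: 24 ten-membered (2Z,6E)-dienone
Product: 26 dienyl triflate, via sodium dienolate 25 (not isolated)
Conditions: NaH, THF, 0 °C → rt; then PhNTf2, 0 °C → rt
Reagents that add atoms: N-phenylbis(trifluoromethanesulfonimide), O=S(=O)(N(c1ccccc1)S(=O)(=O)C(F)(F)F)C(F)(F)F
Why: Thermodynamic deprotonation at C4 (γ to the ketone and α to the lactone carbonyl) gives the linear dienolate, and O-sulfonylation gives the dienyl triflate (enol triflate formation); the conformation inherited from the cyclohexene keeps C2 and C5 cis across the new C3=C4 bond, the equilibrating dienolate should settle with C10 and C3 cis across C1=C2 as the less strained ring form, and the C4 stereocentre is erased.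

**Step 12**
Reactants: 26 dienyl triflate
Product: 27 6,7-dihydro dienyl triflate
Conditions: KO2CN=NCO2K, AcOH, pyridine/CH2Cl2, rt
Reagents that add atoms: none
Why: Diimide reduction (concerted syn transfer of H2) should be fastest at the strained, isolated E-disubstituted C6=C7 alkene and spare the trisubstituted electron-poor dienyl triflate, the furan and the carbonyl groups; no stereocentre is formed.

**Step 13**
Reactants: 27 6,7-dihydro dienyl triflate
Product: 28 (1Z,3E)-dienyl menthyloxy lactone
Conditions: Pd(OAc)2 (cat.), PPh3, HCO2H, n-Bu3N, DMF, 60 °C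
Reagents that add atoms: none
Why: Palladium-catalysed formate reduction of an alkenyl triflate: oxidative addition to zerovalent palladium, formate exchange, loss of CO2 and reductive elimination replace OTf by H with retention of the C1=C2 geometry.

**Step 14**
Reactants: 28 (1Z,3E)-dienyl menthyloxy lactone
Product: 31 target compound CNP0318171.1, via aldehyde ester 29 (not isolated), via sodium enolate 30 (not isolated)
Conditions: NaOMe (1.1 equiv), THF, −40 → 0 °C; then Ac2O, −78 °C → rt
Reagents that add atoms: sodium methoxide, C[O-].[Na+]; acetic anhydride, CC(=O)OC(C)=O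
Why: Methoxide opens the activated pseudo-ester at C18 (acyl substitution), the hemiacetal alkoxide collapses to the C19 aldehyde and menthoxide, menthoxide removes H5 to give the sodium enolate, and O-acetylation gives the enol acetate; sodium chelation between the enolate oxygen and the C18 ester carbonyl is expected to hold the oxygen cis to C4 (Z), and the C5 and C19 stereocentres are erased.

**Compound list**

1 | (E)-pent-3-enoic acid | C/C=C/CC(=O)O | starting material
2 | (E)-1-(imidazol-1-yl)pent-3-en-1-one (acyl imidazolide, not isolated) | C/C=C/CC(=O)n1ccnc1 | intermediate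
3 | (E)-N-methoxy-N-methylpent-3-enamide | C/C=C/CC(=O)N(C)OC | intermediate
4 | bromomagnesium (E)-3-[methoxy(methyl)amino]hepta-1,5-dien-3-olate (not isolated) | C/C=C/CC(O[Mg]Br)(C=C)N(C)OC | intermediate
5 | (E)-hepta-1,5-dien-3-one | C=CC(=O)C/C=C/C | intermediate
6 | (3Z,5E)-3-(tert-butyldimethylsilyloxy)hepta-1,3,5-triene | C=C/C(O[Si](C)(C)C(C)(C)C)=C/C=C/C | intermediate
7 | 5-hydroxyfuran-2(5H)-one | O=C1C=CC(O)O1 | starting material
8 | (+)-menthol, (1S,2R,5S)-2-isopropyl-5-methylcyclohexan-1-ol | CC(C)[C@H]1CC[C@H](C)C[C@@H]1O | starting material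
9 | (5S)-5-[(1S,2R,5S)-menthyloxy]furan-2(5H)-one | O=C1C=C[C@@H](O[C@H]2C[C@@H](C)CC[C@@H]2C(C)C)O1 | intermediate
10 | 3-(bromomethyl)furan | BrCc1ccoc1 | starting material
11 | trimethyl(prop-1-yn-1-yl)silane | CC#C[Si](C)(C)C | starting material
12 | [3-(trimethylsilyl)prop-2-yn-1-yl]lithium (not isolated) | [Li]CC#C[Si](C)(C)C | intermediate
13 | [4-(furan-3-yl)but-1-yn-1-yl]trimethylsilane (not isolated) | C[Si](C)(C)C#CCCc1ccoc1 | intermediate
14 | 3-(but-3-yn-1-yl)furan | C#CCCc1ccoc1 | intermediate
15 | [(E)-4-(furan-3-yl)-2-methylbut-1-en-1-yl]dimethylalane (not isolated) | C[Al](C)/C=C(\C)CCc1ccoc1 | intermediate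
16 | 3-[(E)-4-iodo-3-methylbut-3-en-1-yl]furan | I/C=C(\C)CCc1ccoc1 | intermediate
17 | Diels–Alder adduct: (3S)-3-[(+)-menthyloxy]-4-[(E)-prop-1-enyl]-5-(tert-butyldimethylsilyloxy)-3a,4,7,7a-tetrahydroisobenzofuran-1(3H)-one; cis-fused, H4, H5 and H6 (route numbering) all cis, menthyloxy cis to H5 | C/C=C/[C@H]1C(O[Si](C)(C)C(C)(C)C)=CC[C@H]2C(=O)O[C@H](O[C@H]3C[C@@H](C)CC[C@@H]3C(C)C)[C@@H]12 | intermediate
18 | (3S)-3-[(+)-menthyloxy]-4-[(E)-prop-1-enyl]-3a,4-dihydroisobenzofuran-1,5(3H,7aH)-dione; ring stereochemistry as in 17 | C/C=C/[C@H]1C(=O)C=C[C@H]2C(=O)O[C@H](O[C@H]3C[C@@H](C)CC[C@@H]3C(C)C)[C@@H]12 | intermediate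
19 | [(E)-4-(furan-3-yl)-2-methylbut-1-en-1-yl]lithium (not isolated) | [Li]/C=C(\C)CCc1ccoc1 | intermediate
20 | dichloro[(E)-4-(furan-3-yl)-2-methylbut-1-en-1-yl]cerium (not isolated) | Cl[Ce](Cl)/C=C(\C)CCc1ccoc1 | intermediate
21 | 5-hydroxy-5-[(E)-4-(furan-3-yl)-2-methylbut-1-enyl]-3-[(+)-menthyloxy]-4-[(E)-prop-1-enyl]-3a,4,5,7a-tetrahydroisobenzofuran-1(3H)-one; alkenyl on C1 trans to propenyl on C6, OH cis to propenyl | C/C=C/[C@H]1[C@](O)(/C=C(\C)CCc2ccoc2)C=C[C@H]3C(=O)O[C@H](O[C@H]4C[C@@H](C)CC[C@@H]4C(C)C)[C@@H]13 | intermediate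
22 | potassium alkoxide of 21 (not isolated) | C/C=C/[C@H]1[C@]([O-])(/C=C(\C)CCc2ccoc2)C=C[C@H]3C(=O)O[C@H](O[C@H]4C[C@@H](C)CC[C@@H]4C(C)C)[C@@H]13.[K+] | intermediate
23 | potassium C1(O−)=C10 dienolate of 24 (not isolated) | C[C@@]1(CCc2ccoc2)/C=C(\[O-])/C=C\[C@H]3C(=O)O[C@H](O[C@H]4C[C@@H](C)CC[C@@H]4C(C)C)[C@H]3/C=C/[C@H]1C.[K+] | intermediate
24 | ten-membered dienone: ring C1–C10 with C1 ketone, (2Z) and (6E) alkenes, (8R)-CH3, (9R)-CH3 and 2-(furan-3-yl)ethyl, cis-fused at C4–C5 to the (19S)-menthyloxy γ-lactone C18(=O)–O–C19 | O=C1/C=C\[C@H]2C(=O)O[C@H](O[C@H]3C[C@@H](C)CC[C@@H]3C(C)C)[C@H]2/C=C/[C@@H](C)[C@](C)(CCc4ccoc4)C1 | intermediate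
25 | sodium O–C1=C2–C3=C4 dienolate of 24 (not isolated) | C[C@@]1(CCc2ccoc2)C/C([O-])=C\C=C3\C(=O)O[C@H](O[C@H]4C[C@@H](C)CC[C@@H]4C(C)C)[C@H]3/C=C/[C@H]1C.[Na+] | intermediate
26 | dienyl triflate: C1(OTf)=C2 (C10 cis to C3), C3=C4 (C2 cis to C5), (6E) alkene, (8R,9R), menthyloxy lactone on C4–C5 | C[C@@]1(CCc2ccoc2)C/C(OS(=O)(=O)C(F)(F)F)=C\C=C3\C(=O)O[C@H](O[C@H]4C[C@@H](C)CC[C@@H]4C(C)C)[C@H]3/C=C/[C@H]1C | intermediate
27 | 6,7-dihydro derivative of 26 | C[C@@]1(CCc2ccoc2)C/C(OS(=O)(=O)C(F)(F)F)=C\C=C3\C(=O)O[C@H](O[C@H]4C[C@@H](C)CC[C@@H]4C(C)C)[C@H]3CC[C@H]1C | intermediate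
28 | (1Z,3E)-diene with C4 as the α-carbon of the (19S)-menthyloxy γ-lactone, (8R,9R) | C[C@@]1(CCc2ccoc2)C/C=C\C=C3\C(=O)O[C@H](O[C@H]4C[C@@H](C)CC[C@@H]4C(C)C)[C@H]3CC[C@H]1C | intermediate
29 | methyl (1Z,3E,8R,9R)-5-formyl dienoate (C19 aldehyde, not isolated) | COC(=O)/C1=C/C=C\C[C@@](C)(CCc2ccoc2)[C@H](C)CC[C@@H]1C=O | intermediate
30 | sodium (Z)-enolate of 29 (not isolated) | COC(=O)/C1=C/C=C\C[C@@](C)(CCc2ccoc2)[C@H](C)CC\C1=C\[O-].[Na+] | intermediate
31 | CNP0318171.1: methyl ester with (1Z,3E)-diene, (Z)-C5=C19 enol acetate, (8R,9R) | COC(=O)/C1=C/C=C\C[C@@](C)(CCc2ccoc2)[C@H](C)CC\C1=C\OC(C)=O | target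

**Totals and risks**

Total step count: 14. Longest linear sequence: 11 steps (steps 1, 2, 3, 7, 8, 9, 10, 11, 12, 13, 14).

Most likely to fail:

1. Step 10 (key step). The potassium dienolate formed after the rearrangement may acylate itself across the ring at the lactone carbonyl, or the alkoxide may rearrange through the ring alkene C2=C3 instead of the side-chain alkene. Fallback: a neutral thermal variant that carries no charged oxygen. It sets out from 21, which is silylated (TMSCl, imidazole) to the trimethylsilyl ether F1. Heating F1 in a degassed high-boiling solvent in a sealed tube should give, by the siloxy-Cope rearrangement through the same chair, the ring-expanded trimethylsilyl dienol ether F2. Mild acidic methanolysis of F2 returns the route at 24.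

2. Step 9. The organometallic may enolise the ketone (at C4, γ and next to the lactone carbonyl, or at C6) instead of adding, and C6 may lose its configuration. Fallback: the enone is introduced after the ring expansion. It sets out from 17, which is hydrolysed (1 M HCl, THF) to the saturated ketone F3. Addition of alkenylcerium 20 from the same convex face gives the saturated carbinol F4, and the anionic oxy-Cope rearrangement (now without a competing ring alkene) gives the cyclodec-6-enone F5. Dehydrogenation with IBX can only go towards C2–C3, because C9 is quaternary. It gives 24 or its 2E isomer, the enone F6. Either is converted as in step 11, because the dienolate erases the C2=C3 geometry, and the route is rejoined at 26.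

3. Step 14. Enolate formation may show poor Z/E control, or the extended enolate may scramble its geometry, so that a mixture of enol acetates results. Fallback: the geometry is fixed by a ring before the ester is made. It sets out from 28, which loses menthol with TMSOTf and i-Pr2NEt (acetal-to-enol-ether elimination) to give the enol lactone F7, a 3-ylidene furan-2(3H)-one with C19=C5 inside the five-membered ring. Opening of this enol ester with NaOMe in THF at −78 °C gives the Z enolate directly, because the oxygen and C4 were ring neighbours. The route is rejoined at 30, which is acetylated as in step 14.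

**Further compounds**

F1 | step 10 | trimethylsilyl ether of 21 | C/C=C/[C@H]1[C@](O[Si](C)(C)C)(/C=C(\C)CCc2ccoc2)C=C[C@H]3C(=O)O[C@H](O[C@H]4C[C@@H](C)CC[C@@H]4C(C)C)[C@@H]13
F2 | step 10 | trimethylsilyl C1(OSiMe3)=C10 dienol ether of 24 | C[C@@]1(CCc2ccoc2)/C=C(\O[Si](C)(C)C)/C=C\[C@H]3C(=O)O[C@H](O[C@H]4C[C@@H](C)CC[C@@H]4C(C)C)[C@H]3/C=C/[C@H]1C
F3 | step 9 | saturated ketone: (3S)-3-[(+)-menthyloxy]-4-[(E)-prop-1-enyl]hexahydroisobenzofuran-1,5-dione, ring stereochemistry as in 17 | C/C=C/[C@H]1C(=O)CC[C@H]2C(=O)O[C@H](O[C@H]3C[C@@H](C)CC[C@@H]3C(C)C)[C@@H]12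
F4 | step 9 | saturated carbinol: 2,3-dihydro analogue of 21 | C/C=C/[C@H]1[C@](O)(/C=C(\C)CCc2ccoc2)CC[C@H]3C(=O)O[C@H](O[C@H]4C[C@@H](C)CC[C@@H]4C(C)C)[C@@H]13
F5 | step 9 | cyclodec-6-enone: 2,3-dihydro analogue of 24 | O=C1CC[C@H]2C(=O)O[C@H](O[C@H]3C[C@@H](C)CC[C@@H]3C(C)C)[C@H]2/C=C/[C@@H](C)[C@](C)(CCc4ccoc4)C1
F6 | step 9 | (2E) isomer of dienone 24 | O=C1/C=C/[C@H]2C(=O)O[C@H](O[C@H]3C[C@@H](C)CC[C@@H]3C(C)C)[C@H]2/C=C/[C@@H](C)[C@](C)(CCc4ccoc4)C1
F7 | step 14 | enol lactone: (1Z,3E)-diene with C18(=O)–O–C19H=C5 furan-2(3H)-one, (8R,9R) | C[C@@]1(CCc2ccoc2)C/C=C\C=C3\C(=O)OC=C3CC[C@H]1C
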